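**Plan**
Cuts (chain numbered from the benzylic carbon C1 to the CH2OH carbon C16): C1–aryl (allylic bromide plus arylcopper), C4–C5 (vinylogous aldol) and C14=C15 (Z-selective olefination), leaving (2E,6E)-farnesol, ethyl 3-methylbut-2-enoate, a trifluoroethyl phosphonopropanoate and 4-methoxy-2-methylphenol.
Feature: the only stereocentre, the C5 carbinol, lies δ to C1 across the E-configured C2=C3 alkene that carries the C3 methyl, so C1–C5 is a δ-hydroxy senecioate and C5–C16 a 16-oxygenated farnesal with a Z end; the benzene ring is the only ring and is bought, no ring is formed.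
Forward: farnesol is shortened by three carbons at its tail and re-extended to the Z allylic silyl ether, C1 is raised to the enal, the aldol joins C4 to C5, then ester to bromide, arylation at C1, desilylation and oxidative unmasking of the hydroquinone.
Stereochemistry: 5R from the chiral bisphosphoramide–SiCl4 catalyst; 6E and 10E from farnesol; 14Z from the Still–Gennari reagent; 2E from the s-trans dienolate, kept in the copper coupling.

Key step: step 10

Assumption: the (R,R)-bisphosphoramide is taken to leave the Re face of the aldehyde carbonyl open, the face whose attack gives 5R; should the sense be opposite, the (S,S)-antipode is used and nothing else changes.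

**Route**

Step 1
Reactants: 1 (2E,6E)-farnesol
Product: 2 (2E,6E)-farnesyl 4-methoxybenzyl ether
Conditions: NaH, 4-methoxybenzyl chloride, Bu4NI (cat.), THF/DMF, 0 °C to rt
Reagents that add atoms: 4-methoxybenzyl chloride, COc1ccc(CCl)cc1
Why: Williamson ether synthesis on the allylic alkoxide; the 4-methoxybenzyl ether should survive periodic acid, base and hydride and can later be removed oxidatively beside a silyl ether.

Step 2
Reactants: 2 (2E,6E)-farnesyl 4-methoxybenzyl ether
Product: 4 racemic 2-[(3E,7E)-9-[(4-methoxyphenyl)methoxy]-3,7-dimethylnona-3,7-dien-1-yl]-3,3-dimethyloxirane, via terminal bromohydrin 3 (not isolated)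
Conditions: NBS, THF/H2O, 0 °C; then K2CO3, MeOH, rt
Reagents that add atoms: water, O
Why: Terminal-selective bromohydrin formation of a polyprenyl ether in aqueous THF (bromonium ion at the most exposed trisubstituted alkene, water at the tertiary carbon; the C2=C3 alkene is deactivated by the allylic oxygen), then intramolecular Williamson closure to the epoxide; the new centre is racemic and is destroyed in step 3.

Step 3
Reactants: 4 racemic terminal epoxide
Product: 5 (4E,8E)-10-[(4-methoxyphenyl)methoxy]-4,8-dimethyldeca-4,8-dienal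
Conditions: H5IO6, THF/Et2O, 0 °C
Reagents that add atoms: none
Why: Periodic acid opens the epoxide to the glycol (water entering at the tertiary carbon, so the aldehyde keeps the epoxide oxygen) and cleaves it in a Malaprade glycol cleavage, releasing acetone and leaving the ether and both alkenes untouched.

Step 4
Reactants: 5 (4E,8E)-10-[(4-methoxyphenyl)methoxy]-4,8-dimethyldeca-4,8-dienal; 6 ethyl 2-[bis(2,2,2-trifluoroethoxy)phosphoryl]propanoate
Product: 7 ethyl (2Z,6E,10E)-12-[(4-methoxyphenyl)methoxy]-2,6,10-trimethyldodeca-2,6,10-trienoate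
Conditions: KN(SiMe3)2, 18-crown-6, THF, −78 °C
Reagents that add atoms: none
Why: Still–Gennari variant of the Horner–Wadsworth–Emmons olefination, in which the electron-poor trifluoroethyl phosphonate with a crown-separated potassium ion eliminates fast from the kinetic adduct and should give the Z-configured α-methyl enoate with an unbranched aldehyde.

Step 5
Reactants: 7 Z-enoate
Product: 8 (2Z,6E,10E)-12-[(4-methoxyphenyl)methoxy]-2,6,10-trimethyldodeca-2,6,10-trien-1-ol
Conditions: i-Bu2AlH, CH2Cl2, −78 °C; aqueous potassium sodium tartrate work-up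
Reagents that add atoms: none
Why: 1,2-Reduction of a conjugated ester by i-Bu2AlH should give the allylic alcohol without touching the alkene geometry.

Step 6
Reactants: 8 Z allylic alcohol
Product: 9 tert-butyl{[(2Z,6E,10E)-12-[(4-methoxyphenyl)methoxy]-2,6,10-trimethyldodeca-2,6,10-trien-1-yl]oxy}dimethylsilane
Conditions: TBSCl, imidazole, DMF, rt
Reagents that add atoms: tert-butyldimethylsilyl chloride, CC(C)(C)[Si](C)(C)Cl
Why: Imidazole-promoted silylation of a primary allylic alcohol; this silyl ether is the C16 protecting group carried to the end.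

Step 7
Reactants: 9 silyl ether with 4-methoxybenzyl ether
Product: 10 (2E,6E,10Z)-12-[(tert-butyldimethylsilyl)oxy]-3,7,11-trimethyldodeca-2,6,10-trien-1-ol
Conditions: DDQ, CH2Cl2/pH 7 phosphate buffer, 0 °C
Reagents that add atoms: none
Why: Oxidative cleavage of a 4-methoxybenzyl ether by DDQ (hydride abstraction to the oxocarbenium ion, hydrolysis) under buffered conditions that leave the silyl ether and the alkenes alone; any over-oxidation to the enal only anticipates step 8.

Step 8
Reactants: 10 (2E,6E,10Z)-12-silyloxy farnesol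
Product: 11 (2E,6E,10Z)-12-[(tert-butyldimethylsilyl)oxy]-3,7,11-trimethyldodeca-2,6,10-trienal
Conditions: MnO2, CH2Cl2, rt
Reagents that add atoms: none
Why: Heterogeneous MnO2 oxidation is selective for allylic alcohols, neutral, and should keep the 2E geometry, as in the farnesol-to-farnesal oxidation.

Step 9
Reactants: 12 ethyl 3-methylbut-2-enoate
Product: 13 (1Z)-1-[(tert-butyldimethylsilyl)oxy]-1-ethoxy-3-methylbuta-1,3-diene
Conditions: LiN(i-Pr)2, THF, −78 °C; then DMPU, TBSCl, −78 °C to rt; distillation
Reagents that add atoms: tert-butyldimethylsilyl chloride, CC(C)(C)[Si](C)(C)Cl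
Why: Kinetic γ-deprotonation of the senecioate gives the extended lithium dienolate, and O-silylation in the presence of DMPU should give the silyl ketene acetal; its C1 geometry is not carried into later products.

Step 10
Reactants: 11 (2E,6E,10Z)-12-[(tert-butyldimethylsilyl)oxy]-3,7,11-trimethyldodeca-2,6,10-trienal; 13 (1Z)-1-[(tert-butyldimethylsilyl)oxy]-1-ethoxy-3-methylbuta-1,3-diene
Product: 15 ethyl (2E,5R,6E,10E,14Z)-16-[(tert-butyldimethylsilyl)oxy]-5-hydroxy-3,7,11,15-tetramethylhexadeca-2,6,10,14-tetraenoate, via trichlorosilyl ether 14 (not isolated)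
Conditions: SiCl4 (1.1 equiv), (R,R)-bisphosphoramide (5 mol %; two cyclic phosphoramide units built on (R)-N,N'-dimethyl-1,1'-binaphthalene-2,2'-diamine, joined through their exocyclic N-methyl nitrogens by a pentane-1,5-diyl chain), i-Pr2NEt (0.2 equiv), CH2Cl2, −78 °C; quench into cold sat. aq. NaHCO3
Reagents that add atoms: none
Why: The bisphosphoramide binds SiCl4 and displaces chloride, so that a chiral cationic trichlorosilyl species activates the carbonyl oxygen of 11 and the unsubstituted γ-CH2 of 13 attacks the aldehyde carbon through an open transition state to form C4–C5, after which chloride takes the tert-butyldimethylsilyl group and the aldolate is held as trichlorosilyl ether 14 until the bicarbonate quench. This is the Lewis-base-catalysed, SiCl4-mediated vinylogous Mukaiyama aldol addition of ester-derived silyl dienolates to conjugated aldehydes, applied here to a β,β-disubstituted enal that has no α-hydrogen to enolise. No ring is closed. The single new stereocentre C5 is set by the catalyst alone, which blocks the Si face so that attack on the Re face gives 5R, the dienolate carrying no γ-substituent that could exert a second influence. The step needs γ- over α-attack, secured by the hindered ketene acetal terminus bearing the ethoxy and silyloxy groups, 1,2- over 1,4-addition, secured by the fully substituted β-carbon of the enal, and the 2E alkene, which follows from reaction of the s-trans dienolate. Any 2Z adduct would place the C5 oxygen next to the ester, lactonise to a dihydropyranone and be removed on chromatography, and the amine buffer keeps HCl away from the allylic silyl ether and the trisubstituted alkenes.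

Step 11
Reactants: 15 (5R)-δ-hydroxy enoate
Product: 16 ethyl (2E,5R,6E,10E,14Z)-5,16-bis[(tert-butyldimethylsilyl)oxy]-3,7,11,15-tetramethylhexadeca-2,6,10,14-tetraenoate
Conditions: TBSCl, imidazole, DMF, rt
Reagents that add atoms: tert-butyldimethylsilyl chloride, CC(C)(C)[Si](C)(C)Cl
Why: Imidazole-promoted silylation of the secondary allylic alcohol under non-acidic conditions masks C5–OH for the hydride, bromination and organocopper steps without risk to the C5 centre.

Step 12
Reactants: 16 bis-silyl enoate
Product: 17 (2E,5R,6E,10E,14Z)-5,16-bis[(tert-butyldimethylsilyl)oxy]-3,7,11,15-tetramethylhexadeca-2,6,10,14-tetraen-1-ol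
Conditions: i-Bu2AlH, CH2Cl2, −78 °C; aqueous potassium sodium tartrate work-up
Reagents that add atoms: none
Why: 1,2-Reduction of the conjugated ester by i-Bu2AlH should give the C1 allylic alcohol with the 2E alkene and both silyl ethers intact.

Step 13
Reactants: 17 C1 allylic alcohol
Product: 18 (2E,5R,6E,10E,14Z)-1-bromo-5,16-bis[(tert-butyldimethylsilyl)oxy]-3,7,11,15-tetramethylhexadeca-2,6,10,14-tetraene
Conditions: CBr4, PPh3, CH2Cl2, 0 °C; used crude at once
Reagents that add atoms: carbon tetrabromide, BrC(Br)(Br)Br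
Why: Appel reaction, in which bromide displaces the alkoxyphosphonium ion at the primary allylic carbon under neutral conditions, so that neither allylic transposition nor silyl ether cleavage is expected.

Step 14
Reactants: 19 4-methoxy-2-methylphenol
Product: 20 2-bromo-4-methoxy-6-methylphenol
Conditions: NBS, i-Pr2NH (cat.), CH2Cl2, 0 °C
Reagents that add atoms: N-bromosuccinimide, O=C1CCC(=O)N1Br
Why: Amine-catalysed ortho-bromination of a phenol (electrophilic aromatic substitution delivered next to the hydroxyl), which should go to C6, the only free position ortho to OH, the para position being blocked by the methoxy group.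

Step 15
Reactants: 20 2-bromo-4-methoxy-6-methylphenol
Product: 21 1-bromo-2,5-dimethoxy-3-methylbenzene
Conditions: MeI, K2CO3, acetone, reflux
Reagents that add atoms: iodomethane, CI
Why: Williamson O-methylation of the phenoxide gives the hydroquinone dimethyl ether, which tolerates the organometallic step and can be unmasked oxidatively.

Step 16
Reactants: 18 allylic bromide; 21 1-bromo-2,5-dimethoxy-3-methylbenzene
Product: 24 1-[(2E,5R,6E,10E,14Z)-5,16-bis[(tert-butyldimethylsilyl)oxy]-3,7,11,15-tetramethylhexadeca-2,6,10,14-tetraen-1-yl]-2,5-dimethoxy-3-methylbenzene, via aryllithium 22 (not isolated), via arylcopper 23 (not isolated)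
Conditions: 21 (excess), n-BuLi, THF, −78 °C; CuBr·SMe2, −78 to −40 °C; then 18, −78 to 0 °C
Reagents that add atoms: none
Why: Bromine–lithium exchange and transmetalation give the arylcopper, which should substitute the primary allylic bromide at C1 (copper-mediated SN2 allylic coupling of the kind used for prenylated hydroquinone ethers) with retention of the 2E alkene, attack at the fully substituted C3 being disfavoured.

Step 17
Reactants: 24 bis-silyl dimethoxyarene
Product: 25 (2E,5R,6E,10E,14Z)-1-(2,5-dimethoxy-3-methylphenyl)-3,7,11,15-tetramethylhexadeca-2,6,10,14-tetraene-5,16-diol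
Conditions: Bu4NF, THF, 0 °C to rt
Reagents that add atoms: none
Why: Fluoride-driven desilylation removes the primary and the secondary silyl ether in one operation, and the aryl methyl ethers and the C5 centre are inert to it.

Step 18
Reactants: 25 dimethoxyarene diol
Product: 27 2-[(2E,5R,6E,10E,14Z)-5,16-dihydroxy-3,7,11,15-tetramethylhexadeca-2,6,10,14-tetraen-1-yl]-6-methylbenzene-1,4-diol, via quinone 26 (not isolated)
Conditions: (NH4)2Ce(NO3)6, MeCN/H2O, 0 °C, short contact; Et2O extract shaken with aq. Na2S2O4 under Ar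
Reagents that add atoms: water, O
Why: Oxidative demethylation of the 1,4-dimethoxyarene by (NH4)2Ce(NO3)6 (arene radical cation, ipso attack of water, loss of methanol) should give the 1,4-benzoquinone, and two-electron reduction by dithionite gives the hydroquinone, the isolated alkenes and the two alcohols being expected to tolerate the brief cold oxidation.

**Compound list**
1 | (2E,6E)-farnesol | CC(C)=CCC/C(C)=C/CC/C(C)=C/CO | starting material
2 | (2E,6E)-farnesyl 4-methoxybenzyl ether, 1-methoxy-4-({[(2E,6E)-3,7,11-trimethyldodeca-2,6,10-trien-1-yl]oxy}methyl)benzene | CC(C)=CCC/C(C)=C/CC/C(C)=C/COCc1ccc(OC)cc1 | intermediate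
3 | racemic (6E,10E)-3-bromo-12-[(4-methoxyphenyl)methoxy]-2,6,10-trimethyldodeca-6,10-dien-2-ol (not isolated) | CC(C)(O)C(Br)CC/C(C)=C/CC/C(C)=C/COCc1ccc(OC)cc1 | intermediate
4 | racemic 2-[(3E,7E)-9-[(4-methoxyphenyl)methoxy]-3,7-dimethylnona-3,7-dien-1-yl]-3,3-dimethyloxirane | CC1(C)OC1CC/C(C)=C/CC/C(C)=C/COCc1ccc(OC)cc1 | intermediate
5 | (4E,8E)-10-[(4-methoxyphenyl)methoxy]-4,8-dimethyldeca-4,8-dienal | O=CCC/C(C)=C/CC/C(C)=C/COCc1ccc(OC)cc1 | intermediate
6 | ethyl 2-[bis(2,2,2-trifluoroethoxy)phosphoryl]propanoate | CCOC(=O)C(C)P(=O)(OCC(F)(F)F)OCC(F)(F)F | starting material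
7 | ethyl (2Z,6E,10E)-12-[(4-methoxyphenyl)methoxy]-2,6,10-trimethyldodeca-2,6,10-trienoate | C/C(=C/CC/C(C)=C/CC/C(C)=C/COCc1ccc(OC)cc1)C(=O)OCC | intermediate
8 | (2Z,6E,10E)-12-[(4-methoxyphenyl)methoxy]-2,6,10-trimethyldodeca-2,6,10-trien-1-ol | C/C(=C/CC/C(C)=C/CC/C(C)=C/COCc1ccc(OC)cc1)CO | intermediate
9 | tert-butyl{[(2Z,6E,10E)-12-[(4-methoxyphenyl)methoxy]-2,6,10-trimethyldodeca-2,6,10-trien-1-yl]oxy}dimethylsilane | C/C(=C/CC/C(C)=C/CC/C(C)=C/COCc1ccc(OC)cc1)CO[Si](C)(C)C(C)(C)C | intermediate
10 | (2E,6E,10Z)-12-[(tert-butyldimethylsilyl)oxy]-3,7,11-trimethyldodeca-2,6,10-trien-1-ol | C/C(=C/CC/C(C)=C/CC/C(C)=C/CO)CO[Si](C)(C)C(C)(C)C | intermediate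
11 | (2E,6E,10Z)-12-[(tert-butyldimethylsilyl)oxy]-3,7,11-trimethyldodeca-2,6,10-trienal | C/C(=C/CC/C(C)=C/CC/C(C)=C/C=O)CO[Si](C)(C)C(C)(C)C | intermediate
12 | ethyl 3-methylbut-2-enoate | CCOC(=O)C=C(C)C | starting material
13 | (1Z)-1-[(tert-butyldimethylsilyl)oxy]-1-ethoxy-3-methylbuta-1,3-diene | C=C(C)/C=C(\O[Si](C)(C)C(C)(C)C)OCC | intermediate
14 | ethyl (2E,5R,6E,10E,14Z)-16-[(tert-butyldimethylsilyl)oxy]-3,7,11,15-tetramethyl-5-[(trichlorosilyl)oxy]hexadeca-2,6,10,14-tetraenoate (not isolated) | C/C(=C/CC/C(C)=C/CC/C(C)=C/[C@H](O[Si](Cl)(Cl)Cl)C/C(C)=C/C(=O)OCC)CO[Si](C)(C)C(C)(C)C | intermediate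
15 | ethyl (2E,5R,6E,10E,14Z)-16-[(tert-butyldimethylsilyl)oxy]-5-hydroxy-3,7,11,15-tetramethylhexadeca-2,6,10,14-tetraenoate | C/C(=C/CC/C(C)=C/CC/C(C)=C/[C@H](O)C/C(C)=C/C(=O)OCC)CO[Si](C)(C)C(C)(C)C | intermediate
16 | ethyl (2E,5R,6E,10E,14Z)-5,16-bis[(tert-butyldimethylsilyl)oxy]-3,7,11,15-tetramethylhexadeca-2,6,10,14-tetraenoate | C/C(=C/CC/C(C)=C/CC/C(C)=C/[C@H](O[Si](C)(C)C(C)(C)C)C/C(C)=C/C(=O)OCC)CO[Si](C)(C)C(C)(C)C | intermediate
17 | (2E,5R,6E,10E,14Z)-5,16-bis[(tert-butyldimethylsilyl)oxy]-3,7,11,15-tetramethylhexadeca-2,6,10,14-tetraen-1-ol | C/C(=C/CC/C(C)=C/CC/C(C)=C/[C@H](O[Si](C)(C)C(C)(C)C)C/C(C)=C/CO)CO[Si](C)(C)C(C)(C)C | intermediate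
18 | (2E,5R,6E,10E,14Z)-1-bromo-5,16-bis[(tert-butyldimethylsilyl)oxy]-3,7,11,15-tetramethylhexadeca-2,6,10,14-tetraene | C/C(=C/CC/C(C)=C/CC/C(C)=C/[C@H](O[Si](C)(C)C(C)(C)C)C/C(C)=C/CBr)CO[Si](C)(C)C(C)(C)C | intermediate
19 | 4-methoxy-2-methylphenol | Cc1cc(OC)ccc1O | starting material
20 | 2-bromo-4-methoxy-6-methylphenol | Cc1cc(OC)cc(Br)c1O | intermediate
21 | 1-bromo-2,5-dimethoxy-3-methylbenzene | COc1cc(C)c(OC)c(Br)c1 | intermediate
22 | (2,5-dimethoxy-3-methylphenyl)lithium (not isolated) | [Li]c1cc(OC)cc(C)c1OC | intermediate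
23 | (2,5-dimethoxy-3-methylphenyl)copper (not isolated) | [Cu]c1cc(OC)cc(C)c1OC | intermediate
24 | 1-[(2E,5R,6E,10E,14Z)-5,16-bis[(tert-butyldimethylsilyl)oxy]-3,7,11,15-tetramethylhexadeca-2,6,10,14-tetraen-1-yl]-2,5-dimethoxy-3-methylbenzene | C/C(=C/CC/C(C)=C/CC/C(C)=C/[C@H](O[Si](C)(C)C(C)(C)C)C/C(C)=C/Cc1cc(OC)cc(C)c1OC)CO[Si](C)(C)C(C)(C)C | intermediate
25 | (2E,5R,6E,10E,14Z)-1-(2,5-dimethoxy-3-methylphenyl)-3,7,11,15-tetramethylhexadeca-2,6,10,14-tetraene-5,16-diol | C/C(=C/CC/C(C)=C/CC/C(C)=C/[C@H](O)C/C(C)=C/Cc1cc(OC)cc(C)c1OC)CO | intermediate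
26 | 2-[(2E,5R,6E,10E,14Z)-5,16-dihydroxy-3,7,11,15-tetramethylhexadeca-2,6,10,14-tetraen-1-yl]-6-methylcyclohexa-2,5-diene-1,4-dione (not isolated) | C/C(=C/CC/C(C)=C/CC/C(C)=C/[C@H](O)C/C(C)=C/CC1=CC(=O)C=C(C)C1=O)CO | intermediate
27 | 2-[(2E,5R,6E,10E,14Z)-5,16-dihydroxy-3,7,11,15-tetramethylhexadeca-2,6,10,14-tetraen-1-yl]-6-methylbenzene-1,4-diol | C/C(=C/CC/C(C)=C/CC/C(C)=C/[C@H](O)C/C(C)=C/Cc1cc(O)cc(C)c1O)CO | target

**Count and risks**
Total steps: 18. Longest linear sequence: 15 steps (1–8, 10–13, 16–18).

Step 10. The enantioface discrimination may be insufficient on a β,β-disubstituted enal, and the allylic trichlorosilyl ether may ionise in the chlorosilane medium before the quench. The fallback keeps the C4–C5 aldol bond but sets C5 by reduction. It sets out from 11 and 13, which with BF3·OEt2 in CH2Cl2 at −78 °C should give the racemic aldol, racemic ethyl (2E,6E,10E,14Z)-16-[(tert-butyldimethylsilyl)oxy]-5-hydroxy-3,7,11,15-tetramethylhexadeca-2,6,10,14-tetraenoate F1. MnO2 in CH2Cl2 oxidises the allylic carbinol to ethyl (2E,6E,10E,14Z)-16-[(tert-butyldimethylsilyl)oxy]-3,7,11,15-tetramethyl-5-oxohexadeca-2,6,10,14-tetraenoate F2. Corey–Bakshi–Shibata reduction with (S)-2-methyl-CBS-oxazaborolidine (cat.) and catecholborane in toluene at −78 °C, the alkenyl group acting as the large substituent, should give the 5R alcohol and comes back to the route at 15.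

Step 16. The arylcopper may attack at C3 (SN2′), the 2E geometry may erode, or the crude allylic bromide may decompose before it couples. The fallback replaces the copper substitution by a palladium-catalysed cross-coupling. It sets out from 21, which with n-BuLi in THF at −78 °C and then Bu3SnCl gives tributyl(2,5-dimethoxy-3-methylphenyl)stannane F3. Stille coupling of this stannane with 18 under tris(dibenzylideneacetone)dipalladium Pd2(dba)3 (a zerovalent palladium source) and AsPh3 in THF at 50 °C should join the aryl group to the less hindered allyl terminus and comes back at 24.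

Step 18. The free allylic carbinols may ionise or be oxidised in the acidic cerium medium, which would also endanger the C5 configuration. The fallback oxidises before desilylation, so that both oxygens stay masked while cerium and nitric acid are present. It sets out from 24, which with (NH4)2Ce(NO3)6 in MeCN/H2O at 0 °C should give 2-[(2E,5R,6E,10E,14Z)-5,16-bis[(tert-butyldimethylsilyl)oxy]-3,7,11,15-tetramethylhexadeca-2,6,10,14-tetraen-1-yl]-6-methylcyclohexa-2,5-diene-1,4-dione F4. HF·pyridine in THF/pyridine at 0 °C then removes both silyl groups at the quinone stage and comes back at 26, here isolated, which aqueous Na2S2O4 reduces to 27.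

**Further compounds**
F1 | step 10 | racemic ethyl (2E,6E,10E,14Z)-16-[(tert-butyldimethylsilyl)oxy]-5-hydroxy-3,7,11,15-tetramethylhexadeca-2,6,10,14-tetraenoate | C/C(=C/CC/C(C)=C/CC/C(C)=C/C(O)C/C(C)=C/C(=O)OCC)CO[Si](C)(C)C(C)(C)C
F2 | step 10 | ethyl (2E,6E,10E,14Z)-16-[(tert-butyldimethylsilyl)oxy]-3,7,11,15-tetramethyl-5-oxohexadeca-2,6,10,14-tetraenoate | C/C(=C/CC/C(C)=C/CC/C(C)=C/C(=O)C/C(C)=C/C(=O)OCC)CO[Si](C)(C)C(C)(C)C
F3 | step 16 | tributyl(2,5-dimethoxy-3-methylphenyl)stannane | CCCC[Sn](CCCC)(CCCC)c1cc(OC)cc(C)c1OC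
F4 | step 18 | 2-[(2E,5R,6E,10E,14Z)-5,16-bis[(tert-butyldimethylsilyl)oxy]-3,7,11,15-tetramethylhexadeca-2,6,10,14-tetraen-1-yl]-6-methylcyclohexa-2,5-diene-1,4-dione | C/C(=C/CC/C(C)=C/CC/C(C)=C/[C@H](O[Si](C)(C)C(C)(C)C)C/C(C)=C/CC1=CC(=O)C=C(C)C1=O)CO[Si](C)(C)C(C)(C)C
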